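The carbocycle is built by a ring closure at C5–C6 and the three stereocentres are set independently: C4 from (R)-epichlorohydrin, C8 from D-lactate, C6 by a chiral palladium catalyst.

Locants: ring C1 (C=O), C2=C3, C4 (CH–OMe), C5 (CH2), C6 (quaternary); C8 is the side-chain CH. Everything rests on closing the carbocycle at C5–C6 by intramolecular C-alkylation of an acyclic β-keto allyl ester enolate, whose ω-chloro end carries the C4 stereocentre from (R)-epichlorohydrin. The step exploits the 1,4-relation of the C1 carbonyl and the C4 oxygen and the acidity of C6: one operation makes the ring and leaves C6 as an activated β-keto ester carbon. C6 is then alkylated with a D-lactate-derived α-keto triflate (C8, inversion), the ester is traded for the C6 allyl group by decarboxylative asymmetric allylation, and dehydrogenation gives the enone.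

Key step: step 4

Remark: the target is read as (4S,6S) in the ring with an (R) side-chain methine, that is, methoxy trans to allyl; (R)-epichlorohydrin, allyl acetoacetate, methyl (R)-lactate, 3,4-dimethoxyphenylmagnesium bromide solution and (R)-t-BuPHOX are taken as commercial.

Step 1
Reactants: 1 (R)-epichlorohydrin [(2R)-2-(chloromethyl)oxirane]
Product: 2 (2S)-1-chloro-3-iodopropan-2-ol
Conditions: LiI, AcOH, THF, 0 °C to rt
Reagents that add atoms: lithium iodide, [Li+].[I-]
Why: Acid-assisted SN2 opening of the epoxide by iodide at the unsubstituted carbon (halohydrin formation) leaves the C–O bond of the stereocentre untouched, so the configuration is retained and only the descriptor changes because CH2I outranks CH2Cl.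

Step 2
Reactants: 2 (2S)-1-chloro-3-iodopropan-2-ol
Product: 3 (2S)-1-chloro-3-iodo-2-methoxypropane
Conditions: MeOTf, 2,6-di-tert-butyl-4-methylpyridine, CH2Cl2, 0 °C to rt
Reagents that add atoms: methyl trifluoromethanesulfonate, COS(=O)(=O)C(F)(F)F
Why: O-Methylation of the secondary alcohol with a hard methyl donor and a hindered weak pyridine base never generates the alkoxide, so the halohydrin cannot re-close to an epoxide and scramble its two termini.

Step 3
Reactants: 4 allyl acetoacetate (prop-2-en-1-yl 3-oxobutanoate); 3 (2S)-1-chloro-3-iodo-2-methoxypropane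
Product: 5 prop-2-en-1-yl (6R)-7-chloro-6-methoxy-3-oxoheptanoate
Conditions: 4, NaH then n-BuLi, THF, 0 °C; 3, −78 to 0 °C; aq. NH4Cl
Reagents that add atoms: none
Why: γ-Alkylation of the acetoacetate dianion (β-keto ester dianion alkylation) should occur at the primary iodide far faster than at the chloride, which fixes which terminus of the pseudo-symmetric three-carbon unit becomes C3 and which remains the C5 electrophile, while the stereocentre is not involved.

Step 4
Reactants: 5 prop-2-en-1-yl (6R)-7-chloro-6-methoxy-3-oxoheptanoate
Product: 6 prop-2-en-1-yl (5R)-5-methoxy-2-oxocyclohexane-1-carboxylate (both C1 epimers and the enol)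
Conditions: NaH, NaI (cat.), THF (0.02 M), 0 °C to reflux
Reagents that add atoms: none
Why: NaH gives the chelated sodium enolate of the β-keto ester, whose central carbon (C6) displaces the primary halide at C5 (chloride, relayed through the iodide by NaI) in an intramolecular SN2 reaction that forms the C5–C6 bond and the carbocycle. The closest known reaction type is the cyclisation of ω-halo β-keto ester and ketone enolates to 2-oxocyclohexanecarboxylates and cyclohexanones. The six-membered ring closes in the 6-(enolendo)-exo-tet mode, which is allowed for enolates. C6 forms as both epimers, which is of no consequence because this acidic centre is substituted in step 8 and planarised in step 9, while C4 is a spectator that becomes a true ring stereocentre only because the ester distinguishes C6 from C2. The selectivity needed is C- over O-alkylation (6-exo closure through the enolate oxygen would give a 2-alkylidene tetrahydropyran) and intra- over intermolecular alkylation. A tight sodium chelate in THF and a soft iodide leaving group favour carbon, and high dilution suppresses oligomers.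

Step 5
Reactants: 7 methyl (R)-lactate [methyl (2R)-2-hydroxypropanoate]
Product: 8 (2R)-2-hydroxy-N-methoxy-N-methylpropanamide
Conditions: MeNHOMe·HCl, i-PrMgCl, THF, −20 to 0 °C
Reagents that add atoms: N,O-dimethylhydroxylamine hydrochloride, Cl.CNOC
Why: Aminolysis of the ester by the magnesium amide (Weinreb amide formation, the hydroxyl carried as its magnesium alkoxide) does not touch the stereocentre.

Step 6
Reactants: 8 (2R)-2-hydroxy-N-methoxy-N-methylpropanamide; 9 3,4-dimethoxyphenylmagnesium bromide
Product: 10 (2R)-1-(3,4-dimethoxyphenyl)-2-hydroxypropan-1-one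
Conditions: 9 (2.5 equiv), THF, −20 to 0 °C; aq. NH4Cl
Reagents that add atoms: none
Why: Weinreb ketone synthesis, in which the first equivalent of 9 deprotonates the hydroxyl and the second adds to give a chelated tetrahedral intermediate that collapses only on quench, so over-addition is avoided and the α-stereocentre, held as the magnesium alkoxide, is expected to survive.

Step 7
Reactants: 10 (2R)-1-(3,4-dimethoxyphenyl)-2-hydroxypropan-1-one
Product: 11 (2R)-1-(3,4-dimethoxyphenyl)-1-oxopropan-2-yl trifluoromethanesulfonate
Conditions: Tf2O, 2,6-lutidine, CH2Cl2, −78 °C; cold aqueous work-up; used at once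
Reagents that add atoms: trifluoromethanesulfonic anhydride, O=S(=O)(OS(=O)(=O)C(F)(F)F)C(F)(F)F
Why: O-Triflation at low temperature forms only an S–O bond, so the configuration is retained, and it turns the hydroxyl into a leaving group that the adjacent ketone activates for SN2 displacement.

Step 8
Reactants: 6 prop-2-en-1-yl (5R)-5-methoxy-2-oxocyclohexane-1-carboxylate; 11 (2R)-1-(3,4-dimethoxyphenyl)-1-oxopropan-2-yl trifluoromethanesulfonate
Product: 12 prop-2-en-1-yl (5R)-1-[(2R)-1-(3,4-dimethoxyphenyl)-1-oxopropan-2-yl]-5-methoxy-2-oxocyclohexane-1-carboxylate (both C1 epimers)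
Conditions: 6, NaH, THF, 0 °C; 11, −78 to −20 °C
Reagents that add atoms: none
Why: SN2 alkylation of the stabilised sodium enolate of 6 by the α-keto triflate (the known inversion chemistry of α-sulfonyloxy carbonyl compounds with malonate-type carbanions) should set the side-chain methine C8 by inversion of the lactate-derived centre (the descriptor stays R only because the priorities change), while the new quaternary carbon forms as both epimers, which is harmless because it is planarised in step 9.

Step 9
Reactants: 12 prop-2-en-1-yl (5R)-1-[(2R)-1-(3,4-dimethoxyphenyl)-1-oxopropan-2-yl]-5-methoxy-2-oxocyclohexane-1-carboxylate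
Product: 13 (2S,4R)-2-[(2R)-1-(3,4-dimethoxyphenyl)-1-oxopropan-2-yl]-4-methoxy-2-(prop-2-en-1-yl)cyclohexan-1-one
Conditions: Pd2(dba)3 (2.5 mol %), (R)-t-BuPHOX (6 mol %), THF, 25 °C
Reagents that add atoms: none
Why: Decarboxylative asymmetric allylic alkylation (Tsuji allylation with a chiral phosphinooxazoline), in which zerovalent palladium ionises the allyl ester, loss of CO2 turns both epimers of 12 into one tetrasubstituted palladium enolate, and ligand-controlled recombination should set C6 with allyl trans to the C4 methoxy group; the (R) ligand is chosen by the established facial sense of this ligand class with 2-alkylcyclohexanone enolates, and the substrate's own preference for axial attack trans to an equatorial methoxy group points the same way.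

Step 10
Reactants: 13 (2S,4R)-2-[(2R)-1-(3,4-dimethoxyphenyl)-1-oxopropan-2-yl]-4-methoxy-2-(prop-2-en-1-yl)cyclohexan-1-one
Product: 15 (4S,6S)-6-[(2R)-1-(3,4-dimethoxyphenyl)-1-oxopropan-2-yl]-4-methoxy-6-(prop-2-en-1-yl)cyclohex-2-en-1-one, via silyl enol ether 14 (not isolated)
Conditions: LiN(i-Pr)2, TMSCl, THF, −78 °C; then Pd(OAc)2, MeCN, rt
Reagents that add atoms: none
Why: Saegusa–Ito oxidation, in which kinetic deprotonation should occur at the only unhindered α-methylene (C2, since C6 is quaternary and the C8 methine next to the aryl ketone is shielded by it) and the palladium enolate formed from the silyl enol ether loses the C3 hydrogen to give the C2=C3 enone without touching C4, C6 or C8.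

Compound list
1 | (R)-epichlorohydrin, (2R)-2-(chloromethyl)oxirane | ClC[C@H]1CO1 | starting material
2 | (2S)-1-chloro-3-iodopropan-2-ol | ClC[C@H](O)CI | intermediate
3 | (2S)-1-chloro-3-iodo-2-methoxypropane | ClC[C@H](OC)CI | intermediate
4 | allyl acetoacetate, prop-2-en-1-yl 3-oxobutanoate | CC(=O)CC(=O)OCC=C | starting material
5 | prop-2-en-1-yl (6R)-7-chloro-6-methoxy-3-oxoheptanoate | C=CCOC(=O)CC(=O)CC[C@@H](OC)CCl | intermediate
6 | prop-2-en-1-yl (5R)-5-methoxy-2-oxocyclohexane-1-carboxylate (both C1 epimers and the enol) | C=CCOC(=O)C1C[C@H](OC)CCC1=O | intermediate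
7 | methyl (R)-lactate, methyl (2R)-2-hydroxypropanoate | C[C@@H](O)C(=O)OC | starting material
8 | (2R)-2-hydroxy-N-methoxy-N-methylpropanamide | C[C@@H](O)C(=O)N(C)OC | intermediate
9 | 3,4-dimethoxyphenylmagnesium bromide | COc1ccc([Mg]Br)cc1OC | starting material
10 | (2R)-1-(3,4-dimethoxyphenyl)-2-hydroxypropan-1-one | C[C@@H](O)C(=O)c1ccc(OC)c(OC)c1 | intermediate
11 | (2R)-1-(3,4-dimethoxyphenyl)-1-oxopropan-2-yl trifluoromethanesulfonate | C[C@@H](OS(=O)(=O)C(F)(F)F)C(=O)c1ccc(OC)c(OC)c1 | intermediate
12 | prop-2-en-1-yl (5R)-1-[(2R)-1-(3,4-dimethoxyphenyl)-1-oxopropan-2-yl]-5-methoxy-2-oxocyclohexane-1-carboxylate (both C1 epimers) | C=CCOC(=O)C1([C@@H](C)C(=O)c2ccc(OC)c(OC)c2)C[C@H](OC)CCC1=O | intermediate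
13 | (2S,4R)-2-[(2R)-1-(3,4-dimethoxyphenyl)-1-oxopropan-2-yl]-4-methoxy-2-(prop-2-en-1-yl)cyclohexan-1-one | C=CC[C@@]1([C@@H](C)C(=O)c2ccc(OC)c(OC)c2)C[C@H](OC)CCC1=O | intermediate
14 | trimethylsilyl enol ether of 13 (C1=C2 enol ether, not isolated) | C=CC[C@@]1([C@@H](C)C(=O)c2ccc(OC)c(OC)c2)C[C@H](OC)CC=C1O[Si](C)(C)C | intermediate
15 | (4S,6S)-6-[(2R)-1-(3,4-dimethoxyphenyl)-1-oxopropan-2-yl]-4-methoxy-6-(prop-2-en-1-yl)cyclohex-2-en-1-one | C=CC[C@@]1([C@@H](C)C(=O)c2ccc(OC)c(OC)c2)C[C@H](OC)C=CC1=O | target

Total step count: 10.
Longest linear sequence: 7 steps (steps 1 to 4 and 8 to 10, from 1); the side-chain branch (steps 5 to 7) joins at step 8.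

Steps most likely to fail

Step 8. The hindered tertiary enolate may act as a base towards the triflate, so that elimination to the aryl vinyl ketone followed by conjugate addition would give the unbranched isomer. O-alkylation of the enolate or enolisation of the triflate with loss of configuration at C8 are further ways to fail. The fallback sets out from 6 and comes back at 13. Compound 6 is C-alkylated with commercial racemic 2-bromo-1-(3,4-dimethoxyphenyl)propan-1-one (K2CO3, acetone) to give prop-2-en-1-yl (5R)-1-[1-(3,4-dimethoxyphenyl)-1-oxopropan-2-yl]-5-methoxy-2-oxocyclohexane-1-carboxylate F1 as an epimer mixture. The conditions of step 9 should convert it into (2S,4R)-2-[1-(3,4-dimethoxyphenyl)-1-oxopropan-2-yl]-4-methoxy-2-(prop-2-en-1-yl)cyclohexan-1-one F2 as a pair of C8 epimers, which are diastereomers and are separated by chromatography to give 13. The unwanted epimer is re-equilibrated at C8 with DBU (only this centre is enolisable towards the aryl ketone) and separated again.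

Step 4. Ring closure through the enolate oxygen may outrun closure through carbon, and intermolecular alkylation may compete. The fallback sets out from 5 and comes back at 6, and it removes the ambident oxygen from the ring-forming step while still closing the ring at C5–C6. NaBH4 reduces the ketone to prop-2-en-1-yl (6R)-7-chloro-3-hydroxy-6-methoxyheptanoate F3. Finkelstein exchange (NaI, acetone) gives prop-2-en-1-yl (6R)-3-hydroxy-7-iodo-6-methoxyheptanoate F4. Double deprotonation with LiN(i-Pr)2 (2.2 equiv, THF–DMPU, −78 to 0 °C) and 6-exo-tet C-alkylation of the β-alkoxide ester enolate (Fráter–Seebach-type, the ester oxygen cannot reach the iodide) gives prop-2-en-1-yl (5R)-2-hydroxy-5-methoxycyclohexane-1-carboxylate F5. Dess–Martin periodinane oxidises F5 to 6.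

Step 3. Substitution at the β-branched, β-alkoxy primary iodide may be slow, so that the strongly basic dianion causes dehydrohalogenation or begins to attack the chloride terminus, which would erode the enantiomeric purity. The fallback sets out from 1 and comes back at 5, and it makes the C1–C6 bond by acyl homologation instead of alkylation. Opening of 1 with allylmagnesium chloride and catalytic CuI (THF, −40 °C) gives (2R)-1-chlorohex-5-en-2-ol F6. Methylation as in step 2 gives (5R)-6-chloro-5-methoxyhex-1-ene F7. Ozonolysis (O3, CH2Cl2, −78 °C, then Me2S) gives (4R)-5-chloro-4-methoxypentanal F8. The SnCl2-catalysed Roskamp reaction of F8 with prop-2-en-1-yl diazoacetate gives 5.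

Further compounds
F1 | step 8 | prop-2-en-1-yl (5R)-1-[1-(3,4-dimethoxyphenyl)-1-oxopropan-2-yl]-5-methoxy-2-oxocyclohexane-1-carboxylate (epimers at C1 and at the side-chain carbon) | C=CCOC(=O)C1(C(C)C(=O)c2ccc(OC)c(OC)c2)C[C@H](OC)CCC1=O
F2 | step 8 | (2S,4R)-2-[1-(3,4-dimethoxyphenyl)-1-oxopropan-2-yl]-4-methoxy-2-(prop-2-en-1-yl)cyclohexan-1-one (both side-chain epimers) | C=CC[C@@]1(C(C)C(=O)c2ccc(OC)c(OC)c2)C[C@H](OC)CCC1=O
F3 | step 4 | prop-2-en-1-yl (6R)-7-chloro-3-hydroxy-6-methoxyheptanoate (both C3 epimers) | C=CCOC(=O)CC(O)CC[C@@H](OC)CCl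
F4 | step 4 | prop-2-en-1-yl (6R)-3-hydroxy-7-iodo-6-methoxyheptanoate (both C3 epimers) | C=CCOC(=O)CC(O)CC[C@@H](OC)CI
F5 | step 4 | prop-2-en-1-yl (5R)-2-hydroxy-5-methoxycyclohexane-1-carboxylate (diastereomers at C1 and C2) | C=CCOC(=O)C1C[C@H](OC)CCC1O
F6 | step 3 | (2R)-1-chlorohex-5-en-2-ol | ClC[C@H](O)CCC=C
F7 | step 3 | (5R)-6-chloro-5-methoxyhex-1-ene | ClC[C@H](OC)CCC=C
F8 | step 3 | (4R)-5-chloro-4-methoxypentanal | ClC[C@H](OC)CCC=O
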